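# Proposed synthesis of 3β-acetoxy-agathic acid (28) by a catalytic asymmetric Diels–Alder construction of ring A

Compound numbers are those of the steps and of the compound list below. Locants C1–C20 are the labdane locants of the target; β is the face of the C10 methyl group.

## Analysis of the target

The target 28 is a labdane: a trans-fused decalin (ring A = C1–C5 and C10, ring B = C5–C10) with an exocyclic methylene at C8 (C17) and a six-carbon chain on C9 that ends in an E-configured 3-methyl-2-enoic acid (C13=C14, C15, C16). It has five stereocentres: C3 (β-acetoxy, equatorial), C4 (quaternary; α-methyl C18, axial β-carboxyl C19), C5 (α-H), C9 (α-H, chain β and equatorial) and C10 (quaternary; β-methyl C20). C4, C5 and C10 are contiguous, the C19 carboxyl and the C20 methyl are 1,3-diaxial on the β face, and the C3 oxygen is cis to C19. The sensitive groups are the 8(17)-alkene (it moves into the ring under acid), the trisubstituted enoate (its geometry can be lost by reversible conjugate addition), the secondary acetate (it must outlive the step that frees the acids) and the axial neopentyl C19 carboxyl (hard to reach at its carbonyl carbon). The difficulty lies in two quaternary centres on either side of C5 in an oxygenated ring A, needed as one enantiomer, and in the C9 centre wedged between C10 and the exocyclic alkene. The strategy rests on ring A, in which C3 bears oxygen, C4 a carboxyl carbon, and C5 and C10 carry their carbon substituents (C6 and C9) trans to each other. This is the pattern left by a [4+2] union of a 3-silyloxy-2,4-dienoate (C1–C4 with C19) and an E-2-methyl enal (C10 with C20 and C9, C5 with C6). With a formyl group on C10 and a bromoalkenyl arm on C5, one radical ring closure can then supply ring B, C17 and the C9 centre.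

## Retrosynthetic reasoning

**28 ⇒ 27 (two O–CH3 bonds).** The two acids are unmasked last from the dimethyl ester acetate 27. The cut is placed at the methyl–oxygen bonds and not at the acyl carbons, because the C19 carbonyl is shielded and the acetate would not survive acyl cleavage. The forward step has to be an SN2 dealkylation at the two methyl carbons, for which a secondary acetate offers no reactive carbon.

**27 ⇒ 23 + 25 (C12–C13).** The chain is cut between the sp3 carbon C12 and the alkene carbon C13. This takes the alkene geometry from a stereodefined four-carbon partner, the E enol triflate 25 (one step from methyl acetoacetate 24), and not from an olefination of a methyl ketone, which would give E/Z mixtures. Forward, the primary iodide 23 is converted into the zinc reagent 26 and coupled with retention.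

**23 ⇒ 22 ⇒ 21 ⇒ 20 ⇒ 18 (functional-group changes at C3 and C12).** The acetate is traced to the free 3β-alcohol of 22, and the iodide carbon C12 through alcohol 21 and aldehyde 20 to the nitrile carbon of 18. A nitrile is chosen as the C12 function because it can be reduced in the presence of the hindered C19 ester.

**18 ⇒ 17 ⇒ 16 (C3–H, C4–C18).** The C3 carbinol comes from the ketone 17 by axial hydride delivery, and the C18 methyl from alkylation of the β-keto ester 16. Methyl is introduced last at C4 so that it enters anti to the C10 methyl and the ester ends up axial, as in the target. Both events are placed on the rigid trans-decalin, where the facial bias is predictable.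

**16 ⇒ 15 ⇒ 14 (C8–C9, ring B).** Keto ester 16 is the desilylated form of the bicyclic silyl enol ether 15, and ring B of 15 is opened at C8–C9. Forward, the vinyl bromide of 14 becomes a vinyl radical that closes 6-exo onto the unsaturated nitrile. This one bond gives ring B, leaves the C8=C17 alkene exactly where the target has it without any later methylenation, and sets C9.

**14 ⇒ 13 (C9=C11).** The two carbons C11 and C12 are removed as a cyanomethylene unit, leaving the neopentyl aldehyde of 13; the forward step is a phosphonate olefination.

**13 ⇒ 4 + 12 (C4–C5 and C1–C10, ring A).** This is the key disconnection. Both bonds are cut so that ring A falls into the silyloxydienoate 4 and the E-enal 12, two achiral fragments. What is gained is the C10 quaternary centre, the C5 centre trans to it, and ring A with C3 at the ketone level and C19 as an ester. The forward reaction has to be regioselective (C4 to C5), face-selective at C10 and suprafacial.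

**4 ⇒ 2 ⇒ 1; 12 ⇒ 10 + 11; 10 ⇒ 8 ⇒ 5 + 6.** The diene is the Z silyl enol ether of the vinyl keto ester 2, which comes from the methoxy keto ester 1 by β-elimination. The enal is cut at C5=C10 into aldehyde 10 and the formyl ylide 11, and 10 comes from tert-butyl acetate 5 and 2,3-dibromopropene 6 through ester 8.

## Alternatives that were turned down

**Alternative 1:** intramolecular Diels–Alder reaction of an open chain.
- Disconnection: C5–C10 and C8–C9 are cut together, so both rings open to the acyclic trienal A1. It holds an (E,E)-1-silyloxydiene (C5–C8), an (E)-3-methyl enal (C9=C10, formyl carbon C11) and the C3/C4 pair.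
- Forward key step: heating A1 should give the trans-fused octalin aldehyde A2 by intramolecular [4+2].
- For: two rings, two C–C bonds and the centres C5, C8, C9 and C10 form in one step; the trans fusion is encoded in the enal geometry; C9 arises next to an epimerisable formyl group. On bonds and rings per step it is stronger than the chosen plan.
- Against:
  - (a) A1 must already contain the quaternary C4 next to the C3 carbinol, made on an open chain with no ring to bias it. The hardest stereochemical problem and the absolute configuration are pushed into the precursor.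
  - (b) The silyl dienol ether of A1 must be generated in the presence of a second enal that also has γ-hydrogens (C1, C20).
  - (c) The new C5–C10 bond joins a carbon bearing the quaternary C4 to a fully substituted dienophile carbon, and a β,β-disubstituted enal is a poor dienophile. Long heating of a heat- and acid-sensitive dienol ether is expected, and the endo/exo ratio (trans versus cis fusion) is not assured.
  - (d) A2 is a β-silyloxy aldehyde prone to elimination. It still needs C6=C7 reduced, C8–O turned into C8=CH2 and the whole chain built from C11.
- Comparison: the chosen plan makes fewer bonds in its key step. In its place it offers two simple achiral fragments (4 and 12), a catalyst that fixes the absolute configuration, and construction of the C3/C4 pair on a rigid decalin.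

**Alternative 2:** reductive aldol closure of ring A.
- Disconnection: C3–C4, opening ring A of the hydroxy ester A4 to the acrylate aldehyde A3. A3 is a ring B cyclohexane (C9 masked as a dioxolane) with the methyl and a 3-oxopropyl arm on C10 and a 2-propenoate unit on C5.
- Forward key step: conjugate reduction of the acrylate by [(Ph3P)CuH]6 places a hydrogen on its terminal CH2, the future C18 methyl, and the copper enolate formed at C4 is trapped by the C3 aldehyde in an intramolecular aldol reaction.
- For: C3 and C4 are created together in the ring-forming step, the C18 methyl needs no separate alkylation, and C3 arrives as the carbinol. On this point it is stronger than the chosen route, which needs desilylation, methylation and reduction and relies on substrate bias twice.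
- Against:
  - The geometry of the fully substituted enolate is not controlled and the aldol is reversible, so the equatorial-OH/axial-ester relation is not assured.
  - A3 must be supplied as one enantiomer with the trans C5/C10 pair and the quaternary C10 in place, so the key step does not answer the absolute stereochemical question.
  - After A4, nothing of C8, C17 or the chain exists. A ketone at C9, next to quaternary C10, must become a C–H centre carrying six carbons, with a new stereocentre and a methylene at C8.
- Comparison: one ring and one bond, against one ring, two bonds and the absolute configuration in the chosen step. The chosen adduct 13 already carries the formyl and vinyl bromide handles for ring B, C17 and C9.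

**Alternative 3:** quinone Diels–Alder reaction for ring B.
- Disconnection: C5–C6 and C9–C10, to 2-methoxy-5-methyl-1,4-benzoquinone A5 and the silyloxydiene A6, which carries C11–C13 and C16 as a ketal-protected methyl ketone.
- Forward key step: [4+2] across the methyl-bearing double bond of A5 under the appropriate enantiomer of the chelating Lewis acid TiCl2[BINOLate] (tetravalent titanium), bound to the C4 carbonyl and the methoxy oxygen, to give the cis-fused endo adduct A7.
- For: this is the most convergent plan. Most of the chain carbons and an oxygen at C8 (a direct handle for the 8(17)-methylene) arrive with A6, and C10 is set under catalyst control. On convergence and on the C8 handle it is stronger than the chosen route, which spends five steps on the chain.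
- Against:
  - The adduct is cis-fused. C5 and C9 have the wrong configuration and both must be inverted by enolisation; at C5 the cis/trans balance of such 10-methyl decalindiones does not reliably favour trans.
  - Ring A emerges with carbonyls at C1 and C4 and an enol ether at C3. The C1 oxygen must be removed, and the C4 carbonyl carbon must become a quaternary carbon bearing methyl and carboxyl, with two C–C bonds to form under stereocontrol. This is a long redox and functional-group sequence.
- Comparison: the chosen route delivers ring A with C3 at the ketone level, C19 as an ester and the trans C5/C10 relation fixed by alkene geometry. It pays for this with a linear attachment of the chain.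

Key step: step 6

Assumption: the face selection in step 6 is taken from the accepted binding model of N-protonated oxazaborolidines with α-substituted enals; on that model the catalyst prepared from (R)-diphenyl(pyrrolidin-2-yl)methanol, tri(o-tolyl)boroxine and HNTf2 gives 13, and the equally available (S) antipode would be used if the adduct proved to be the mirror image.

Assumption: the E/Z ratio of nitrile 14 is of no consequence, since both alkene carbons become sp3 in step 8.

## Route

Step 1
Reactants: 1 methyl 5-methoxy-3-oxopentanoate
Product: 2 methyl 3-oxopent-4-enoate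
Conditions: TsOH·H2O (cat.), neat, 120 °C, reduced pressure, product distilled as formed and used at once
Reagents that add atoms: none
Why: Acid-catalysed β-elimination of methanol from a β-methoxy ketone; distilling the vinyl ketone out of the acid keeps it from polymerising.

Step 2
Reactants: 2 methyl 3-oxopent-4-enoate
Product: 4 methyl (2Z)-3-[(tert-butyldimethylsilyl)oxy]penta-2,4-dienoate, via lithium dienolate 3 (not isolated)
Conditions: LiN(SiMe3)2, THF, −78 °C (2 added to the base); TBSOTf, −78 → 0 °C
Reagents that add atoms: tert-butyldimethylsilyl triflate, CC(C)(C)[Si](C)(C)OS(=O)(=O)C(F)(F)F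
Why: O-Silylation of the lithium-chelated β-keto ester enolate, in which lithium holds the two oxygens cis, should give the Z enol ether; the ester then lies trans to the vinyl group, on the outside of the s-cis diene, as a reactive diene needs.

Step 3
Reactants: 5 tert-butyl acetate; 6 2,3-dibromopropene
Product: 8 tert-butyl 4-bromopent-4-enoate, via lithium ester enolate 7 (not isolated)
Conditions: LiN(i-Pr)2, THF, −78 °C; then 6, −78 → 0 °C
Reagents that add atoms: none
Why: Ester enolate alkylation (SN2) at the allylic bromide; the vinylic bromide is inert and the tert-butyl ester suppresses Claisen self-condensation.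

Step 4
Reactants: 8 tert-butyl 4-bromopent-4-enoate
Product: 10 4-bromopent-4-enal, via aluminium hemiacetal 9 (not isolated)
Conditions: i-Bu2AlH (1.05 equiv), CH2Cl2, −78 °C; MeOH, then aq. KNa tartrate
Reagents that add atoms: none
Why: Partial reduction of an ester; the tetrahedral aluminium hemiacetal is stable at −78 °C and collapses to the aldehyde only on work-up.

Step 5
Reactants: 10 4-bromopent-4-enal; 11 2-(triphenylphosphoranylidene)propanal
Product: 12 (2E)-6-bromo-2-methylhepta-2,6-dienal
Conditions: toluene, 90 °C
Reagents that add atoms: none
Why: Wittig olefination with a stabilised formyl ylide, which is E-selective; the conjugated enal product is much less electrophilic than 10 and does not react further.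

Step 6
Reactants: 4 methyl (2Z)-3-[(tert-butyldimethylsilyl)oxy]penta-2,4-dienoate; 12 (2E)-6-bromo-2-methylhepta-2,6-dienal
Product: 13 methyl (1S,5S,6S)-6-(3-bromobut-3-en-1-yl)-2-[(tert-butyldimethylsilyl)oxy]-5-formyl-5-methylcyclohex-2-ene-1-carboxylate
Conditions: (R)-tetrahydro-3,3-diphenyl-1-(o-tolyl)-1H,3H-pyrrolo[1,2-c][1,3,2]oxazaborole·HNTf2 (20 mol %), diene in excess, CH2Cl2, −78 → −20 °C; Et3N quench
Reagents that add atoms: none
Why: The boron of the cationic oxazaborolidine binds the formyl oxygen of 12 and lowers its LUMO, and 4 then adds as a normal-demand diene in a [4+2] cycloaddition; the closest known reaction type is the oxazaborolidinium-catalysed Diels–Alder reaction of 2-silyloxybutadienes with α-substituted enals, in which an α,β-disubstituted enal is among the slowest partners. Bond formation is concerted but unsymmetrical: the ester-bearing terminus of 4 (C4, the β-carbon of its silyl enol ether) is well advanced towards the enal β-carbon C5 before the CH2 terminus C1 joins the α-carbon C10. Ring A is thereby closed as a cyclohexene in a single cycloaddition across the s-cis diene, with two new σ bonds (C4–C5 and C1–C10) and the C2=C3 silyl enol ether left in the ring. The orientation is dictated by the silyloxy group on C3, which makes C4 the electron-rich terminus and stabilises positive charge at C3 in the transition state, the same sense as a Michael–Michael sequence. C10 is set by the catalyst: the enal binds s-trans with its formyl C–H against the ring oxygen and its C=C over the near phenyl group, which with the (R)-ligand leaves the Si face of C10 (CHO > C5 > CH3) open and gives the 10β-methyl centre. C5 is set by the alkene geometry, because suprafacial addition to the E enal places C6 and the formyl carbon C9 trans on ring A, the relation that later becomes the trans ring fusion. C4 should arise with the ester cis to the formyl group through the formyl-endo approach to the Z diene, but this centre is re-formed in steps 9 and 10, so endo/exo control is not required. What the step needs is that cycloaddition outruns Mukaiyama-type addition to the activated carbonyl and protodesilylation of 4; the ester damps the nucleophilicity of C4, the bulky silyl group resists transfer, the diene is used in excess at low temperature, and the vinyl bromide and the ester take no part.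

Step 7
Reactants: 13 ring A aldehyde
Product: 14 methyl (1S,5R,6S)-6-(3-bromobut-3-en-1-yl)-2-[(tert-butyldimethylsilyl)oxy]-5-[(E)-2-cyanoethenyl]-5-methylcyclohex-2-ene-1-carboxylate (E isomer drawn; C9=C11, nitrile carbon C12)
Conditions: (EtO)2P(O)CH2CN, NaH, THF, 0 °C → rt
Reagents that add atoms: diethyl (cyanomethyl)phosphonate, CCOP(=O)(CC#N)OCC
Why: Horner–Wadsworth–Emmons olefination; the small phosphonate anion reaches the neopentyl, non-enolisable aldehyde, and silyl enol ether, ester and vinyl bromide tolerate the weakly basic conditions. The descriptor at ring carbon 5 changes from S to R only because the alkenyl group ranks below the ring carbon in the sequence rules; no bond at that centre is touched.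

Step 8
Reactants: 14 unsaturated nitrile
Product: 15 methyl 3-[(tert-butyldimethylsilyl)oxy]-13,14,15,16-tetranorlabda-2,8(17)-dien-12-nitrile-19-oate (trans-decalin; 4β-H, 5α-H, 9α-H, 10β-CH3; CH2CN on C9 β)
Conditions: Bu3SnH (1.3 equiv) and AIBN (cat.) added slowly, benzene (0.01 M), 80 °C
Reagents that add atoms: none
Why: Vinyl radical cyclisation: the stannyl radical removes bromine, the σ-vinyl radical at C8 adds 6-exo-trig to C9 (β-carbon of the unsaturated nitrile) through a chair-like transition state with the tether diequatorial on ring A and the cyanovinyl group pseudo-equatorial, giving the trans-decalin with H9 α and the C8=C17 alkene directly; the α-cyano radical is then reduced by the stannane.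

Step 9
Reactants: 15 bicyclic silyl enol ether
Product: 16 methyl 3-oxo-13,14,15,16-tetranorlabd-8(17)-en-12-nitrile-19-oate (β-keto ester, keto/enol mixture; 4α-CO2Me drawn)
Conditions: Bu4NF, AcOH, THF, 0 °C
Reagents that add atoms: none
Why: Fluoride cleaves the Si–O bond and acetic acid protonates the enolate; C4 becomes epimerisable, so the configuration it received in step 6 no longer matters.

Step 10
Reactants: 16 β-keto ester
Product: 17 methyl 3-oxo-13,14,15,16-tetranorlabd-8(17)-en-12-nitrile-19-oate with 4α-CH3 (C18) and 4β-CO2Me (C19)
Conditions: MeI, K2CO3, acetone, 50 °C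
Reagents that add atoms: iodomethane, CI
Why: C-Alkylation of a β-keto ester enolate; on the trans-decalin the β face of C4 is screened by the 1,3-diaxial C10 methyl, so the methyl should enter from the α face and leave the ester axial, and the base is too weak to touch the CH2CN protons.

Step 11
Reactants: 17 methylated keto ester
Product: 18 methyl 3β-hydroxy-13,14,15,16-tetranorlabd-8(17)-en-12-nitrile-19-oate
Conditions: NaBH4, MeOH, 0 °C
Reagents that add atoms: none
Why: Ketone reduction by axial hydride delivery from the α face (the β face carries the axial ester and the C10 methyl), which should give the equatorial 3β-alcohol; ester and nitrile are inert to NaBH4.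

Step 12
Reactants: 18 hydroxy nitrile
Product: 20 methyl 3β-hydroxy-12-oxo-13,14,15,16-tetranorlabd-8(17)-en-19-oate, via N-aluminio aldimine 19 (not isolated)
Conditions: i-Bu2AlH (2.3 equiv), CH2Cl2, −78 °C; aq. KNa tartrate, then aq. citric acid
Reagents that add atoms: water, O
Why: Nitrile reduction stops at the aluminium aldimine, which is hydrolysed on work-up; one equivalent of hydride is consumed by the hydroxyl, and the axial neopentyl C19 ester, flanked by the C10 methyl, should react much more slowly at −78 °C.

Step 13
Reactants: 20 hydroxy aldehyde
Product: 21 methyl 3β,12-dihydroxy-13,14,15,16-tetranorlabd-8(17)-en-19-oate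
Conditions: NaBH4, MeOH, 0 °C
Reagents that add atoms: none
Why: Chemoselective aldehyde reduction; no stereocentre is formed.

Step 14
Reactants: 21 diol
Product: 22 methyl 3β-hydroxy-12-iodo-13,14,15,16-tetranorlabd-8(17)-en-19-oate
Conditions: PPh3, I2, imidazole (premixed), CH2Cl2, 0 °C; then 21
Reagents that add atoms: iodine, II
Why: Appel-type iodination; only the primary alkoxyphosphonium ion can be displaced by iodide (SN2), while the secondary neopentyl C3 hydroxyl cannot and is returned on work-up. Pre-forming the iodophosphonium salt leaves no free iodine to attack the 8(17)-alkene.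

Step 15
Reactants: 22 iodo alcohol
Product: 23 methyl 3β-acetoxy-12-iodo-13,14,15,16-tetranorlabd-8(17)-en-19-oate
Conditions: Ac2O, Et3N, DMAP (cat.), CH2Cl2, rt
Reagents that add atoms: acetic anhydride, CC(=O)OC(C)=O
Why: DMAP-catalysed O-acylation with retention at C3; it installs the final acetate and removes the only acidic proton before the organozinc step.

Step 16
Reactants: 24 methyl acetoacetate
Product: 25 methyl (2E)-3-{[(trifluoromethyl)sulfonyl]oxy}but-2-enoate
Conditions: Tf2O, aq. Me4NOH, hexanes, 5–10 °C
Reagents that add atoms: triflic anhydride, O=S(=O)(OS(=O)(=O)C(F)(F)F)C(F)(F)F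
Why: O-Triflation of the non-chelated tetramethylammonium enolate in its extended form should give the E enol triflate (triflate trans to ester), the geometry needed for C13=C14.

Step 17
Reactants: 23 iodo acetate; 25 methyl (2E)-3-{[(trifluoromethyl)sulfonyl]oxy}but-2-enoate
Product: 27 dimethyl 3β-acetoxylabda-8(17),13E-diene-15,19-dioate, via alkylzinc iodide 26 (not isolated)
Conditions: Zn dust (activated with Me3SiCl and BrCH2CH2Br), DMA, 40 °C; then 25, Pd(PPh3)4 (5 mol %), THF, 25 → 45 °C
Reagents that add atoms: none
Why: Negishi coupling: zinc inserts into the primary C–I bond (acetate, esters and the alkene are tolerated), the alkyl group is transferred to the alkenylpalladium species formed from 25, and reductive elimination forms C12–C13 with retention of the E geometry.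

Step 18
Reactants: 27 dimethyl ester acetate
Product: 28 3β-acetoxylabda-8(17),13E-diene-15,19-dioic acid (3β-acetoxy-agathic acid)
Conditions: LiI (excess), 2,6-lutidine, reflux, N2; then 1 M HCl, 0 °C
Reagents that add atoms: none
Why: SN2 dealkylation of both methyl esters by iodide at the methyl carbons, which is indifferent to the shielding of the C19 carbonyl; a secondary acetate offers no carbon open to SN2 and should survive, and no stereocentre is touched.

## Compound list

1 | methyl 5-methoxy-3-oxopentanoate | COCCC(=O)CC(=O)OC | starting material
2 | methyl 3-oxopent-4-enoate | C=CC(=O)CC(=O)OC | intermediate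
3 | lithium (2Z)-1-methoxy-1-oxopenta-2,4-dien-3-olate | C=C/C([O-])=C/C(=O)OC.[Li+] | intermediate
4 | methyl (2Z)-3-[(tert-butyldimethylsilyl)oxy]penta-2,4-dienoate | C=C/C(O[Si](C)(C)C(C)(C)C)=C/C(=O)OC | intermediate
5 | tert-butyl acetate | CC(=O)OC(C)(C)C | starting material
6 | 2,3-dibromopropene | C=C(Br)CBr | starting material
7 | lithium 1-(tert-butoxy)ethen-1-olate | C=C([O-])OC(C)(C)C.[Li+] | intermediate
8 | tert-butyl 4-bromopent-4-enoate | C=C(Br)CCC(=O)OC(C)(C)C | intermediate
9 | diisobutylaluminium hemiacetal of 8 | C=C(Br)CCC(O[Al](CC(C)C)CC(C)C)OC(C)(C)C | intermediate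
10 | 4-bromopent-4-enal | C=C(Br)CCC=O | intermediate
11 | 2-(triphenylphosphoranylidene)propanal | CC(C=O)=P(c1ccccc1)(c1ccccc1)c1ccccc1 | starting material
12 | (2E)-6-bromo-2-methylhepta-2,6-dienal | O=C/C(C)=C/CCC(Br)=C | intermediate
13 | methyl (1S,5S,6S)-6-(3-bromobut-3-en-1-yl)-2-[(tert-butyldimethylsilyl)oxy]-5-formyl-5-methylcyclohex-2-ene-1-carboxylate (labdane locants: C2=C3 silyl enol ether; 4α-CO2Me; 5α-H; bromobutenyl arm C6–C8 and C17 on C5; 10β-CH3; formyl carbon C9 on C10) | C=C(Br)CC[C@@H]1[C@@](C)(C=O)CC=C(O[Si](C)(C)C(C)(C)C)[C@H]1C(=O)OC | intermediate
14 | methyl (1S,5R,6S)-6-(3-bromobut-3-en-1-yl)-2-[(tert-butyldimethylsilyl)oxy]-5-[(E)-2-cyanoethenyl]-5-methylcyclohex-2-ene-1-carboxylate | C=C(Br)CC[C@@H]1[C@@](C)(/C=C/C#N)CC=C(O[Si](C)(C)C(C)(C)C)[C@H]1C(=O)OC | intermediate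
15 | methyl 3-[(tert-butyldimethylsilyl)oxy]-13,14,15,16-tetranorlabda-2,8(17)-dien-12-nitrile-19-oate (4β-H) | C=C1CC[C@@H]2[C@](C)(CC=C(O[Si](C)(C)C(C)(C)C)[C@H]2C(=O)OC)[C@H]1CC#N | intermediate
16 | methyl 3-oxo-13,14,15,16-tetranorlabd-8(17)-en-12-nitrile-19-oate (4β-H, epimerisable) | C=C1CC[C@@H]2[C@](C)(CCC(=O)[C@H]2C(=O)OC)[C@H]1CC#N | intermediate
17 | methyl 3-oxo-13,14,15,16-tetranorlabd-8(17)-en-12-nitrile-19-oate (4α-CH3, 4β-CO2Me) | C=C1CC[C@@H]2[C@](C)(CCC(=O)[C@]2(C)C(=O)OC)[C@H]1CC#N | intermediate
18 | methyl 3β-hydroxy-13,14,15,16-tetranorlabd-8(17)-en-12-nitrile-19-oate | C=C1CC[C@@H]2[C@](C)(CC[C@H](O)[C@]2(C)C(=O)OC)[C@H]1CC#N | intermediate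
19 | N,O-bis(diisobutylaluminio) aldimine of 18 | C=C1CC[C@@H]2[C@](C)(CC[C@H](O[Al](CC(C)C)CC(C)C)[C@]2(C)C(=O)OC)[C@H]1CC=N[Al](CC(C)C)CC(C)C | intermediate
20 | methyl 3β-hydroxy-12-oxo-13,14,15,16-tetranorlabd-8(17)-en-19-oate | C=C1CC[C@@H]2[C@](C)(CC[C@H](O)[C@]2(C)C(=O)OC)[C@H]1CC=O | intermediate
21 | methyl 3β,12-dihydroxy-13,14,15,16-tetranorlabd-8(17)-en-19-oate | C=C1CC[C@@H]2[C@](C)(CC[C@H](O)[C@]2(C)C(=O)OC)[C@H]1CCO | intermediate
22 | methyl 3β-hydroxy-12-iodo-13,14,15,16-tetranorlabd-8(17)-en-19-oate | C=C1CC[C@@H]2[C@](C)(CC[C@H](O)[C@]2(C)C(=O)OC)[C@H]1CCI | intermediate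
23 | methyl 3β-acetoxy-12-iodo-13,14,15,16-tetranorlabd-8(17)-en-19-oate | C=C1CC[C@@H]2[C@](C)(CC[C@H](OC(C)=O)[C@]2(C)C(=O)OC)[C@H]1CCI | intermediate
24 | methyl acetoacetate | CC(=O)CC(=O)OC | starting material
25 | methyl (2E)-3-{[(trifluoromethyl)sulfonyl]oxy}but-2-enoate | C/C(OS(=O)(=O)C(F)(F)F)=C\C(=O)OC | intermediate
26 | alkylzinc iodide from 23 (C12–ZnI) | C=C1CC[C@@H]2[C@](C)(CC[C@H](OC(C)=O)[C@]2(C)C(=O)OC)[C@H]1CC[Zn]I | intermediate
27 | dimethyl 3β-acetoxylabda-8(17),13E-diene-15,19-dioate | C=C1CC[C@@H]2[C@](C)(CC[C@H](OC(C)=O)[C@]2(C)C(=O)OC)[C@H]1CC/C(C)=C/C(=O)OC | intermediate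
28 | 3β-acetoxylabda-8(17),13E-diene-15,19-dioic acid (3β-acetoxy-agathic acid) | C=C1CC[C@@H]2[C@](C)(CC[C@H](OC(C)=O)[C@]2(C)C(=O)O)[C@H]1CC/C(C)=C/C(=O)O | target

## Step count and least certain steps

Total step count: 18. Longest linear sequence: 15 steps (steps 3–15, 17 and 18); the diene (steps 1 and 2) and the enol triflate (step 16) are side branches.

**Step 6 (key step).**
- What may go wrong: the cycloaddition may be too slow for a trisubstituted enal and an ester-bearing diene. The strongly acidic catalyst then has time to cause protodesilylation of the diene or Mukaiyama-type addition to the carbonyl. Face selection may also be eroded or reversed by the β-substituent.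
- A reversed face selection is answered by the antipodal ligand (see the assumption).
- Fallback, from 4 and 12 back to 18: the two fragments are combined without any chiral catalyst, thermally in toluene at 140 °C in a sealed vessel, to give 13 together with the mirror image of 13 F1. Steps 7–11 are then run on the racemate, so that each numbered compound is accompanied by its enantiomer: the mirror image of 14 F2, the mirror image of 15 F3, the mirror image of 16 F4, the mirror image of 17 F5 and the mirror image of 18 F6. Esterification of the racemic alcohol with (S)-O-methylmandelic acid (DCC, DMAP) gives two diastereomers, the (S)-O-methylmandelate of 18 F7 and the (S)-O-methylmandelate of the mirror image of 18 F8, which are separated on silica. F7 is cleaved with K2CO3 in MeOH and the route is rejoined at 18.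

**Step 8.**
- What may go wrong: the vinyl radical may be reduced before it cyclises, or may abstract the activated C4 hydrogen through a six-membered transition state. Selectivity at C9 may be poor if the pseudo-axial transition state competes.
- Fallback, from 14 back to 15: a two-electron ring closure replaces the radical chain. Stoichiometric Ni(cod)2 (zerovalent nickel) with Et3N in MeCN adds oxidatively to the vinyl bromide, the alkenylnickel species adds 6-exo to the unsaturated nitrile, and protonation of the resulting nickel keteniminate on aqueous NH4Cl work-up gives 15 without a free radical. No new compound is made.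

**Step 12.**
- What may go wrong: the C19 ester may be over-reduced, helped by the neighbouring aluminium alkoxide and the second equivalent of hydride. Part of the aldimine may also be lost on work-up.
- Fallback, from 18 back to 20: the hydroxyl is first masked (Et3SiOTf, 2,6-lutidine) as the 3β-triethylsilyl ether of 18 F9. This needs only 1.1 equiv of i-Bu2AlH at −78 °C and gives the 3β-triethylsilyloxy aldehyde F10. Desilylation (AcOH, THF, H2O) returns 20.

**Step 17.**
- What may go wrong: zinc insertion next to the bulky decalin may be slow, the zinc reagent may be protonated, β-hydride elimination may occur at palladium, or the alkene geometry may be partly lost.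
- Fallback, from 22 back to 27: the C13=C14 alkene is made by olefination instead of coupling. Iodide 22 is alkylated with 2-lithio-2-methyl-1,3-dithiane (2.2 equiv, THF, −78 → −20 °C) to the dithiane alcohol F11. Hydrolysis (MeI, CaCO3, aq. MeCN) gives the hydroxy methyl ketone F12. Horner–Wadsworth–Emmons reaction with trimethyl phosphonoacetate (NaH, THF) gives dimethyl 3β-hydroxylabda-8(17),13E-diene-15,19-dioate F13; the geometric selectivity of this olefination is only moderate, so careful chromatography is needed. Acetylation (Ac2O, Et3N, DMAP) gives 27.

**Step 18.**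
- What may go wrong: the enoate may isomerise by reversible iodide addition at high temperature, the C19 ester may be demethylated incompletely, or the acetate may be partly lost.
- Fallback, from 27 back to 28: the three ester functions are cleaved in sequence and the acetate is put back. LiOH in aq. THF/MeOH removes the C15 methyl ester and the acetate to give the 3β-hydroxy 15-acid 19-methyl ester F14; its carboxylate is no longer a Michael acceptor. n-PrSLi in HMPA then demethylates C19 to 3β-hydroxyagathic acid F15. Ac2O in pyridine, followed by aqueous hydrolysis of the mixed anhydride, gives 28.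

## Further compounds

F1 | step 6 | mirror image of 13: methyl (1R,5R,6R)-6-(3-bromobut-3-en-1-yl)-2-[(tert-butyldimethylsilyl)oxy]-5-formyl-5-methylcyclohex-2-ene-1-carboxylate | C=C(Br)CC[C@H]1[C@](C)(C=O)CC=C(O[Si](C)(C)C(C)(C)C)[C@@H]1C(=O)OC
F2 | step 6 | mirror image of 14: methyl (1R,5S,6R)-6-(3-bromobut-3-en-1-yl)-2-[(tert-butyldimethylsilyl)oxy]-5-[(E)-2-cyanoethenyl]-5-methylcyclohex-2-ene-1-carboxylate | C=C(Br)CC[C@H]1[C@](C)(/C=C/C#N)CC=C(O[Si](C)(C)C(C)(C)C)[C@@H]1C(=O)OC
F3 | step 6 | mirror image of 15 | C=C1CC[C@H]2[C@@](C)(CC=C(O[Si](C)(C)C(C)(C)C)[C@@H]2C(=O)OC)[C@@H]1CC#N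
F4 | step 6 | mirror image of 16 | C=C1CC[C@H]2[C@@](C)(CCC(=O)[C@@H]2C(=O)OC)[C@@H]1CC#N
F5 | step 6 | mirror image of 17 | C=C1CC[C@H]2[C@@](C)(CCC(=O)[C@@]2(C)C(=O)OC)[C@@H]1CC#N
F6 | step 6 | mirror image of 18 | C=C1CC[C@H]2[C@@](C)(CC[C@@H](O)[C@@]2(C)C(=O)OC)[C@@H]1CC#N
F7 | step 6 | (S)-O-methylmandelate of 18: methyl 3β-[(2S)-2-methoxy-2-phenylacetoxy]-13,14,15,16-tetranorlabd-8(17)-en-12-nitrile-19-oate | C=C1CC[C@@H]2[C@](C)(CC[C@H](OC(=O)[C@@H](OC)c3ccccc3)[C@]2(C)C(=O)OC)[C@H]1CC#N
F8 | step 6 | (S)-O-methylmandelate of the mirror image of 18 | C=C1CC[C@H]2[C@@](C)(CC[C@@H](OC(=O)[C@@H](OC)c3ccccc3)[C@@]2(C)C(=O)OC)[C@@H]1CC#N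
F0 | step 8 | none | none
F9 | step 12 | methyl 3β-(triethylsilyloxy)-13,14,15,16-tetranorlabd-8(17)-en-12-nitrile-19-oate | C=C1CC[C@@H]2[C@](C)(CC[C@H](O[Si](CC)(CC)CC)[C@]2(C)C(=O)OC)[C@H]1CC#N
F10 | step 12 | methyl 12-oxo-3β-(triethylsilyloxy)-13,14,15,16-tetranorlabd-8(17)-en-19-oate | C=C1CC[C@@H]2[C@](C)(CC[C@H](O[Si](CC)(CC)CC)[C@]2(C)C(=O)OC)[C@H]1CC=O
F11 | step 17 | methyl 3β-hydroxy-12-(2-methyl-1,3-dithian-2-yl)-13,14,15,16-tetranorlabd-8(17)-en-19-oate | C=C1CC[C@@H]2[C@](C)(CC[C@H](O)[C@]2(C)C(=O)OC)[C@H]1CCC1(C)SCCCS1
F12 | step 17 | methyl 3β-hydroxy-13-oxo-14,15-dinorlabd-8(17)-en-19-oate | C=C1CC[C@@H]2[C@](C)(CC[C@H](O)[C@]2(C)C(=O)OC)[C@H]1CCC(C)=O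
F13 | step 17 | dimethyl 3β-hydroxylabda-8(17),13E-diene-15,19-dioate | C=C1CC[C@@H]2[C@](C)(CC[C@H](O)[C@]2(C)C(=O)OC)[C@H]1CC/C(C)=C/C(=O)OC
F14 | step 18 | 3β-hydroxy-19-methoxy-19-oxolabda-8(17),13E-dien-15-oic acid | C=C1CC[C@@H]2[C@](C)(CC[C@H](O)[C@]2(C)C(=O)OC)[C@H]1CC/C(C)=C/C(=O)O
F15 | step 18 | 3β-hydroxylabda-8(17),13E-diene-15,19-dioic acid | C=C1CC[C@@H]2[C@](C)(CC[C@H](O)[C@]2(C)C(=O)O)[C@H]1CC/C(C)=C/C(=O)O
A1 | alternative 1 | acyclic trienal with E,E-1-(triethylsilyloxy)diene, E-3-methyl enal, 3-OTBS and quaternary C4 | O=C/C=C(C)/CC[C@H](O[Si](C)(C)C(C)(C)C)[C@](C)(C(=O)OC)/C=C/C=C/O[Si](CC)(CC)CC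
A2 | alternative 1 | trans-fused octalin aldehyde with 8β-triethylsilyloxy group | O=C[C@H]1[C@@H](O[Si](CC)(CC)CC)C=C[C@@H]2[C@]1(C)CC[C@H](O[Si](C)(C)C(C)(C)C)[C@]2(C)C(=O)OC
A3 | alternative 2 | ring B acrylate aldehyde with C9 dioxolane | C1CC[C@@H](C(=C)C(=O)OC)[C@](C)(CCC=O)C13OCCO3
A4 | alternative 2 | 3β-hydroxy trans-decalin ester with C9 dioxolane | C1CC[C@@H]2[C@](C)(CC[C@H](O)[C@]2(C)C(=O)OC)C13OCCO3
A5 | alternative 3 | 2-methoxy-5-methyl-1,4-benzoquinone | COC1=CC(=O)C(C)=CC1=O
A6 | alternative 3 | 2-silyloxydiene with ketal-protected methyl ketone chain | C=C/C(O[Si](C)(C)C(C)(C)C)=C/CCC1(C)OCCO1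
A7 | alternative 3 | cis-fused endo quinone adduct | C1(O[Si](C)(C)C(C)(C)C)=CC[C@H]2[C@](C)(C(=O)C=C(OC)C2=O)[C@@H]1CCC1(C)OCCO1
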